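**Plan**

- Retrosynthesis: the four MOM ethers are removed last, the C4 ketone is unmasked from a spiro-1,3-dithiane, and the C3–C4 and O1–C8a bonds are then cut together. This gives a ring A dithiane (16) and a ring B (R)-aryloxirane (11).
- Enabling feature: C4 is an aryl ketone carbon on ring A, so it can act as a 2-lithio-1,3-dithiane carbanion. O1–C2–C3 is the O–C–C unit of a terminal epoxide. C8a, the ring A carbon ortho to C4, can carry fluoride for displacement by the alkoxide that epoxide opening releases.
- Forward order: ring B arm (resorcinol → bis-MOM ether → geranyl arene → chloroketone → chlorohydrin → epoxide); ring A arm (5-fluororesorcinol → aldehyde → dithiane → bis-MOM ether); a one-pot [3+3] annulation joins both arms and closes the pyran ring (ring C); then dithiane hydrolysis and MOM removal.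
- Stereochemistry: C2 is set by catalyst-controlled asymmetric transfer hydrogenation of the chloroketone and carried through the epoxide. It never sits β to a free carbonyl under basic conditions, so retro-oxa-Michael racemisation is avoided. The E-alkene comes from geranyl bromide.

Key step: step 9

Assumption: resorcinol, geranyl bromide, 2-chloro-N-methoxy-N-methylacetamide and 5-fluororesorcinol are taken as purchased. Organolithium intermediates are drawn as monomers with a covalent Li bond. Geranyl = (2E)-3,7-dimethylocta-2,6-dien-1-yl; MOM = methoxymethyl. Flavanone numbering: O1, C2, C3, C4, C4a, C5–C8, C8a; ring A is the benzo ring, ring B the 2-aryl group, ring C the pyranone.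

**Route**

Step 1
Reactants: 1 resorcinol
Product: 2 1,3-bis(methoxymethoxy)benzene
Conditions: MOMCl, i-Pr2NEt, CH2Cl2, 0 °C → rt
Reagents that add atoms: chloromethyl methyl ether (MOMCl), COCCl
Why: Williamson-type O-alkylation of both phenols with the reactive chloromethyl ether gives the MOM acetals that later direct both metalations.

Step 2
Reactants: 2 1,3-bis(methoxymethoxy)benzene; 3 geranyl bromide
Product: 5 2-geranyl-1,3-bis(methoxymethoxy)benzene, via 2-lithio-1,3-bis(methoxymethoxy)benzene 4 (not isolated)
Conditions: n-BuLi, THF, 0 °C → rt; CuI (10 mol %), then 3, −78 °C → rt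
Reagents that add atoms: geranyl bromide (compound 3), CC(C)=CCC/C(C)=C/CBr
Why: Directed ortho-metalation at the position flanked by both OMOM groups, followed by copper-catalysed SN2 allylation at the primary carbon of 3, should keep the E-alkene and give the linear geranyl arene.

Step 3
Reactants: 5 2-geranyl-1,3-bis(methoxymethoxy)benzene; 6 2-chloro-N-methoxy-N-methylacetamide
Product: 9 2-chloro-1-[3-geranyl-2,4-bis(methoxymethoxy)phenyl]ethan-1-one, via ring-lithiated arene 7 (not isolated), via lithium hemiaminal adduct 8 (not isolated)
Conditions: n-BuLi, TMEDA, THF, −78 → 0 °C; then 6, −78 °C; AcOH, −78 °C → rt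
Reagents that add atoms: 2-chloro-N-methoxy-N-methylacetamide (compound 6), CON(C)C(=O)CCl
Why: A second directed ortho-metalation can only occur next to one OMOM group (C4 and C6 are equivalent), and Weinreb ketone synthesis through the chelated adduct 8 stops at the ketone without touching the C–Cl bond.

Step 4
Reactants: 9 2-chloro-1-[3-geranyl-2,4-bis(methoxymethoxy)phenyl]ethan-1-one
Product: 10 (1R)-2-chloro-1-[3-geranyl-2,4-bis(methoxymethoxy)phenyl]ethan-1-ol
Conditions: RuCl[(S,S)-TsDPEN](p-cymene) (1 mol %), HCO2H/Et3N (5:2), EtOAc, rt
Reagents that add atoms: none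
Why: Noyori–Ikariya asymmetric transfer hydrogenation: the Ru–H/N–H unit of the (S,S)-catalyst delivers hydride through the six-membered transition state with the aryl group held against the p-cymene ligand, the sense that gives (S)-1-arylethanols from aryl methyl ketones and that is named R here because CH2Cl outranks the aryl group, while isolated alkenes and MOM ethers stay inert.

Step 5
Reactants: 10 (1R)-2-chloro-1-[3-geranyl-2,4-bis(methoxymethoxy)phenyl]ethan-1-ol
Product: 11 (2R)-2-[3-geranyl-2,4-bis(methoxymethoxy)phenyl]oxirane
Conditions: 2 M aq. NaOH, THF/MeOH, 0 °C → rt; used after filtration through basic alumina, no silica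
Reagents that add atoms: none
Why: Intramolecular Williamson etherification (3-exo-tet) displaces the primary chloride with the carbinol oxygen, so the stereocenter is not touched and the R configuration is retained.

Step 6
Reactants: 12 5-fluororesorcinol
Product: 14 2-fluoro-4,6-dihydroxybenzaldehyde, via aryl iminium chloride 13 (not isolated)
Conditions: POCl3, DMF, MeCN, 0 °C → rt; then H2O, 50 °C
Reagents that add atoms: N,N-dimethylformamide, CN(C)C=O; water, O
Why: Vilsmeier–Haack formylation should attack the position para to one hydroxyl and ortho to the other (C4 and C6 are equivalent), as is usual for 5-substituted resorcinols, and water hydrolyses the iminium salt 13.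

Step 7
Reactants: 14 2-fluoro-4,6-dihydroxybenzaldehyde
Product: 15 2-(2-fluoro-4,6-dihydroxyphenyl)-1,3-dithiane
Conditions: HS(CH2)3SH, BF3·OEt2 (20 mol %), THF/CH2Cl2, 0 °C → rt
Reagents that add atoms: propane-1,3-dithiol, SCCCS
Why: Lewis-acid-catalysed dithioacetalisation of the aldehyde installs the temporary 1,3-dithiane ring, and it is done before MOM protection because BF3 together with a thiol would cleave MOM ethers.

Step 8
Reactants: 15 2-(2-fluoro-4,6-dihydroxyphenyl)-1,3-dithiane
Product: 16 2-[2-fluoro-4,6-bis(methoxymethoxy)phenyl]-1,3-dithiane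
Conditions: MOMCl, i-Pr2NEt, CH2Cl2/DMF, 0 °C → rt
Reagents that add atoms: chloromethyl methyl ether (MOMCl), COCCl
Why: Williamson-type O-alkylation of both phenols, with the weakly nucleophilic dithiane sulfur atoms not alkylated irreversibly under amine base.

Step 9
Reactants: 16 2-[2-fluoro-4,6-bis(methoxymethoxy)phenyl]-1,3-dithiane; 11 (2R)-2-[3-geranyl-2,4-bis(methoxymethoxy)phenyl]oxirane
Product: 19 (2S)-2-[3-geranyl-2,4-bis(methoxymethoxy)phenyl]-5,7-bis(methoxymethoxy)spiro[chromane-4,2'-[1,3]dithiane], via 2-lithio-1,3-dithiane 17 (not isolated), via lithium alkoxide 18 (not isolated)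
Conditions: n-BuLi (1.0 equiv), THF/HMPA (10:1), −78 °C; 11, −78 → 0 °C; then 60 °C
Reagents that add atoms: none
Why: Proposed new method: n-BuLi removes the C–H between the two sulfur atoms of 16 (the HMPA-solvated base follows acidity and not the coordination that drives ring metalation), the carbanion 17 opens oxirane 11 by SN2 attack at its unsubstituted CH2 to make the C3–C4 bond, and the C2 alkoxide 18 thus released adds on warming to the fluorine-bearing carbon of ring A ortho to the dithiane carbon and expels LiF to make the O1–C8a bond. The closest known reaction types are the Corey–Seebach alkylation of 2-aryl-2-lithio-1,3-dithianes with terminal epoxides and the intramolecular SNAr etherification of 3-(2-fluoroaryl)propanols to chromans, and only their merger into a one-pot [3+3] annulation is new. The pyran ring (ring C) closes by a 6-exo-trig addition–elimination at the aromatic carbon, helped by the fully substituted dithiane carbon in the tether, by the inductive pull of the two meta OMOM groups and by the affinity of lithium for fluoride. No stereocenter is created: C2 is carried over from 11 untouched because the nucleophile attacks the neighbouring CH2 and the oxygen only gains a new partner (the descriptor changes from R to S solely through the CIP ranking), and the spiro carbon is not stereogenic. The step needs lithiation at the dithiane and not at the ring, attack at the CH2 and not at the benzylic carbon of the epoxide, and displacement of F and not of the ortho OMOM group; these are secured by the acidity of the S2C–H bond, by the bulk of the tertiary carbanion together with the ortho OMOM shield of the benzylic carbon, and by fluoride being the far better SNAr nucleofuge. With C4 held as a thioketal there is no β-aryloxy ketone in the basic medium, so ring opening by retro-oxa-Michael reaction and loss of configuration cannot occur.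

Step 10
Reactants: 19 (2S)-2-[3-geranyl-2,4-bis(methoxymethoxy)phenyl]-5,7-bis(methoxymethoxy)spiro[chromane-4,2'-[1,3]dithiane]
Product: 20 (2S)-2-[3-geranyl-2,4-bis(methoxymethoxy)phenyl]-5,7-bis(methoxymethoxy)chroman-4-one
Conditions: MeI (excess), CaCO3, MeCN/H2O (9:1), 45 °C
Reagents that add atoms: water, O
Why: Alkylative dithiane hydrolysis (S-methylation, ring opening to an aryl-stabilised thionium ion, capture by water) runs at near-neutral pH buffered by CaCO3, so the MOM ethers, the alkenes and the now epimerisable C2 should be left alone.

Step 11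
Reactants: 20 (2S)-2-[3-geranyl-2,4-bis(methoxymethoxy)phenyl]-5,7-bis(methoxymethoxy)chroman-4-one
Product: 21 sanggenol A
Conditions: 3 M aq. HCl, MeOH, 30–40 °C, stopped at full conversion
Reagents that add atoms: none
Why: Acid-catalysed acetal exchange of the four aryl MOM ethers with methanol liberates the phenols, and dilute acid at mild temperature is chosen to outrun cyclisation of the geranyl chain and ionisation at C2.

**Compound list**

1 | resorcinol | Oc1cccc(O)c1 | starting material
2 | 1,3-bis(methoxymethoxy)benzene | COCOc1cccc(OCOC)c1 | intermediate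
3 | geranyl bromide, (2E)-1-bromo-3,7-dimethylocta-2,6-diene | CC(C)=CCC/C(C)=C/CBr | starting material
4 | 2-lithio-1,3-bis(methoxymethoxy)benzene | [Li]c1c(OCOC)cccc1OCOC | intermediate
5 | 2-geranyl-1,3-bis(methoxymethoxy)benzene | COCOc1cccc(OCOC)c1C/C=C(\C)CCC=C(C)C | intermediate
6 | 2-chloro-N-methoxy-N-methylacetamide | CON(C)C(=O)CCl | starting material
7 | 4-lithio-2-geranyl-1,3-bis(methoxymethoxy)benzene (Li ortho to one OMOM group) | [Li]c1ccc(OCOC)c(C/C=C(\C)CCC=C(C)C)c1OCOC | intermediate
8 | lithium hemiaminal adduct of 7 and 6 (chelated tetrahedral intermediate) | [Li]OC(CCl)(N(C)OC)c1ccc(OCOC)c(C/C=C(\C)CCC=C(C)C)c1OCOC | intermediate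
9 | 2-chloro-1-[3-geranyl-2,4-bis(methoxymethoxy)phenyl]ethan-1-one | O=C(CCl)c1ccc(OCOC)c(C/C=C(\C)CCC=C(C)C)c1OCOC | intermediate
10 | (1R)-2-chloro-1-[3-geranyl-2,4-bis(methoxymethoxy)phenyl]ethan-1-ol | O[C@@H](CCl)c1ccc(OCOC)c(C/C=C(\C)CCC=C(C)C)c1OCOC | intermediate
11 | (2R)-2-[3-geranyl-2,4-bis(methoxymethoxy)phenyl]oxirane | C1O[C@@H]1c1ccc(OCOC)c(C/C=C(\C)CCC=C(C)C)c1OCOC | intermediate
12 | 5-fluororesorcinol (5-fluorobenzene-1,3-diol) | Oc1cc(O)cc(F)c1 | starting material
13 | (2-fluoro-4,6-dihydroxybenzylidene)dimethyliminium chloride | C[N+](C)=Cc1c(O)cc(O)cc1F.[Cl-] | intermediate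
14 | 2-fluoro-4,6-dihydroxybenzaldehyde | O=Cc1c(O)cc(O)cc1F | intermediate
15 | 2-(2-fluoro-4,6-dihydroxyphenyl)-1,3-dithiane | Oc1cc(O)c(C2SCCCS2)c(F)c1 | intermediate
16 | 2-[2-fluoro-4,6-bis(methoxymethoxy)phenyl]-1,3-dithiane | COCOc1cc(OCOC)c(C2SCCCS2)c(F)c1 | intermediate
17 | 2-lithio-2-[2-fluoro-4,6-bis(methoxymethoxy)phenyl]-1,3-dithiane | [Li]C1(SCCCS1)c1c(F)cc(OCOC)cc1OCOC | intermediate
18 | lithium (1S)-1-[3-geranyl-2,4-bis(methoxymethoxy)phenyl]-2-{2-[2-fluoro-4,6-bis(methoxymethoxy)phenyl]-1,3-dithian-2-yl}ethan-1-olate | [Li]O[C@@H](CC1(SCCCS1)c1c(F)cc(OCOC)cc1OCOC)c1ccc(OCOC)c(C/C=C(\C)CCC=C(C)C)c1OCOC | intermediate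
19 | (2S)-2-[3-geranyl-2,4-bis(methoxymethoxy)phenyl]-5,7-bis(methoxymethoxy)spiro[chromane-4,2'-[1,3]dithiane] | COCOc1cc(OCOC)c2c(c1)O[C@@H](CC21SCCCS1)c1ccc(OCOC)c(C/C=C(\C)CCC=C(C)C)c1OCOC | intermediate
20 | (2S)-2-[3-geranyl-2,4-bis(methoxymethoxy)phenyl]-5,7-bis(methoxymethoxy)chroman-4-one | COCOc1cc(OCOC)c2c(c1)O[C@@H](CC2=O)c1ccc(OCOC)c(C/C=C(\C)CCC=C(C)C)c1OCOC | intermediate
21 | sanggenol A, (2S)-2-(3-geranyl-2,4-dihydroxyphenyl)-5,7-dihydroxychroman-4-one | CC(C)=CCC/C(C)=C/Cc1c(O)ccc([C@@H]2CC(=O)c3c(O)cc(O)cc3O2)c1O | target

**Step count**

Total steps: 11. Longest linear sequence: 8 steps (steps 1–5, then 9–11); the ring A arm (steps 6–8) joins at step 9.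

**Steps most likely to fail**

1. Step 9 (proposed new method). What may go wrong: metalation of ring A at the C–H bonds flanked by F/OMOM or OMOM/OMOM, followed by loss of LiF to an aryne; attack at, or ionisation of, the benzylic carbon of the electron-rich epoxide; stalling at the open-chain alkoxide because fluoride displacement on a ring without a strong acceptor is slow. The fallback gives up the annulation and uses a known reaction type, the rhodium-catalysed asymmetric conjugate arylation of chromones to flavanones. It sets out from 5, which is lithiated as in step 3 and quenched with B(OMe)3 and then dilute acid to give [3-geranyl-2,4-bis(methoxymethoxy)phenyl]boronic acid F1. Purchased 5,7-dihydroxy-4H-chromen-4-one is protected with MOMCl and NaH in DMF to give 5,7-bis(methoxymethoxy)-4H-chromen-4-one F2. Addition of F1 to F2 with [Rh(OH)(cod)]2 and an electron-poor atropisomeric bisphosphine such as MeO-F12-BIPHEP (the antipode that delivers the aryl group to the face giving 2S) in toluene/water should give 20 directly, and the route is rejoined at compound 20 before step 11.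

2. Step 11. What may go wrong: acid-promoted cyclisation of the geranyl chain onto either flanking phenol or addition of solvent to its alkenes; loss of configuration at C2 through acid-assisted heterolysis of the C2–O1 bond (the benzylic cation is stabilised by the 2',4'-dioxygenated ring B) or through ring opening to the chalcone. The fallback inverts the order of unmasking so that the acid step never sees the ketone. It sets out from 19, whose four MOM ethers are cleaved with dilute HCl in MeOH while C4 is still a thioketal (no enolisable carbonyl and no ortho-acyl activation of O1 as a leaving group) to give (2S)-2-(3-geranyl-2,4-dihydroxyphenyl)spiro[chromane-4,2'-[1,3]dithiane]-5,7-diol F3. Neutral alkylative hydrolysis of F3 (MeI, CaCO3, aqueous MeCN) then gives 21, so the fallback comes back at the target itself.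

3. Step 3. What may go wrong: deprotonation at the benzylic–allylic CH2 of the geranyl chain (lateral metalation assisted by the flanking OMOM groups) in place of ring metalation, leading to alkene migration or acylation in the chain. The fallback generates the same aryllithium by halogen–lithium exchange, which is faster than any deprotonation. It sets out from 2, which is brominated para to one OMOM group (NBS, MeCN, 0 °C) to give 1-bromo-2,4-bis(methoxymethoxy)benzene F4. Lithium diisopropylamide in THF at −78 °C metalates F4 between the two OMOM groups without touching the bromide, and allylation with 3 and catalytic CuI gives 1-bromo-3-geranyl-2,4-bis(methoxymethoxy)benzene F5. Treatment of F5 with n-BuLi at −78 °C gives aryllithium 7, which is acylated with 6 as in step 3, and the route is rejoined at compound 9.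

**Further compounds**

F1 | step 9 | [3-geranyl-2,4-bis(methoxymethoxy)phenyl]boronic acid | OB(O)c1ccc(OCOC)c(C/C=C(\C)CCC=C(C)C)c1OCOC
F2 | step 9 | 5,7-bis(methoxymethoxy)-4H-chromen-4-one | COCOc1cc(OCOC)c2c(c1)occc2=O
F3 | step 11 | (2S)-2-(3-geranyl-2,4-dihydroxyphenyl)spiro[chromane-4,2'-[1,3]dithiane]-5,7-diol | Oc1cc(O)c2c(c1)O[C@@H](CC21SCCCS1)c1ccc(O)c(C/C=C(\C)CCC=C(C)C)c1O
F4 | step 3 | 1-bromo-2,4-bis(methoxymethoxy)benzene | COCOc1ccc(Br)c(OCOC)c1
F5 | step 3 | 1-bromo-3-geranyl-2,4-bis(methoxymethoxy)benzene | Brc1ccc(OCOC)c(C/C=C(\C)CCC=C(C)C)c1OCOC
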